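**Retrosynthetic overview**

1. Target ⇒ stearoylation of the C3 primary alcohol of a tetrahydrofuran carbinol. The tetrahydrofuran (second ring) ⇒ 5-exo capture by C1–OH of the C4 end of a pentadienyl cation released from C15 of an open-arm triene triol (SN2''-type etherification).
2. Triene triol ⇒ reduction of an α-alkylidene δ-lactone ⇒ aldol condensation of a C14 lactone with a C6 enal. The 7-OH/Δ8(Z) unit ⇒ singlet-oxygen ene reaction on the E-cyclononene.
3. Nine-membered carbocycle (first ring) ⇒ amine-catalysed intramolecular conjugate addition forging C4a–C11a in an acyclic C14 trienedial; the β-methyl enal adds through its α-carbon, so its methyl becomes the exocyclic methylene.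
4. Trienedial ⇒ (E,E)-farnesal + crotonaldehyde (cross-metathesis) ⇒ (E,E)-farnesol.
5. Ring order: carbocycle first (both ring-fusion centres), temporary δ-lactone, tetrahydrofuran last.

Assumption: names use the biogenetic xenicane numbering (C1 = ring OCH2, C3 = CH2O-acyl carbon, C4 = quaternary carbon, C4a/C11a = ring fusion, C7 = carbinol carbon, C11 = methylidene carbon, C12–C15 = side chain); where a name and a SMILES differ, the SMILES is authoritative.

**Route**

Step 1
Reactants: 1 (2E,6E)-farnesol
Product: 2 (2E,6E)-farnesal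
Conditions: MnO2 (15 equiv), CH2Cl2, 23 °C
Reagents that add atoms: none
Why: MnO2 allylic-alcohol oxidation stops at the enal and leaves the isolated trisubstituted olefins and their geometry untouched.

Step 2
Reactants: 2 (2E,6E)-farnesal; 3 (E)-but-2-enal (crotonaldehyde)
Product: 4 (2E,6E,10E)-3,7-dimethyldodeca-2,6,10-trienedial
Conditions: 3 (5 equiv), second-generation Hoveyda–Grubbs catalyst RuCl2(SIMes)(=CH-C6H4-2-OiPr) (5 mol%), CH2Cl2, 40 °C
Reagents that add atoms: none
Why: Olefin cross-metathesis; the terminal isopropylidene is the only alkene of 2 that is both electron-rich and unhindered enough to enter the Ru cycle (the enal olefin is electron-poor, the central olefin is flanked by two chains), and enal partners give the E-enal.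

Step 3
Reactants: 4 (2E,6E,10E)-3,7-dimethyldodeca-2,6,10-trienedial
Product: 6 2-[(1R,4E,9R)-9-(hydroxymethyl)-4-methyl-8-methylidenecyclonon-4-en-1-yl]ethan-1-ol, via cyclised dialdehyde 5 (not isolated)
Conditions: (S)-2-[diphenyl(trimethylsilyloxy)methyl]pyrrolidine (30 mol%), PhCO2H (30 mol%), toluene, 23 °C, 4 added over 24 h (2 mM final); then NaBH4, EtOH, 0 °C
Reagents that add atoms: none
Why: Proposed new method: the amine turns the unhindered β-monosubstituted enal into an iminium ion (electrophilic C4a) and the β-methyl enal into its exocyclic dienamine, whose α-carbon (C11a) adds to C4a to close the nine-membered ring while the proton lost from the methyl group leaves the exocyclic methylene (the endocyclic dienamine would have to place a second ring double bond in the E-cyclononene and is disfavoured); the closest known reaction type is the secondary-amine-catalysed intramolecular dienamine Michael (Rauhut–Currier-type) cyclisation of tethered enals to five- and six-membered rings, extended here to a nine-membered ring by pseudo-high dilution; C4a is set by addition anti to the CPh2OSiMe3 group of the (S)-catalyst iminium ion (target configuration), C11a settles trans with both arms pseudo-equatorial on the E-cyclononene while still enolisable, and the NaBH4 quench fixes it before the β,γ-unsaturated aldehyde can conjugate.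

Step 4
Reactants: 6 2-[(1R,4E,9R)-9-(hydroxymethyl)-4-methyl-8-methylidenecyclonon-4-en-1-yl]ethan-1-ol
Product: 8 (4aR,7E,11aR)-7-methyl-11-methylidene-cyclonona[c]pyran-3-one δ-lactone (C1H2–O2–C3(=O)–C4H2, trans-fused), via lactol 7 (not isolated)
Conditions: TEMPO (20 mol%), PhI(OAc)2 (3 equiv), CH2Cl2, 23 °C
Reagents that add atoms: none
Why: Oxoammonium-mediated oxidative lactonisation of a 1,5-diol: the unhindered CH2CH2OH arm is oxidised first, the aldehyde is trapped by the C1 hydroxyl as the lactol and oxidised on, and the alkenes and ring-fusion centres are untouched.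

Step 5
Reactants: 8 (4aR,7E,11aR)-lactone
Product: 10 (4aR,7S,8Z,11aR)-7-hydroxy-7-methyl-11-methylidene-Δ8-cyclonona[c]pyran-3-one δ-lactone, via hydroperoxide 9 (not isolated)
Conditions: O2, tetraphenylporphyrin (1 mol%), white LED, CH2Cl2, −20 °C; then PPh3, 0 °C
Reagents that add atoms: dioxygen O=O
Why: Schenck ene reaction of singlet oxygen, chemoselective for the trisubstituted E-olefin over the 1,1-disubstituted methylene; oxygen is delivered to C7 from the exposed outer face of the E-cyclononene (7S, the face that gives the 7S,8S-epoxides of this ring class) with suprafacial abstraction of the aligned H-9, so the double bond moves to C8=C9 as the strain-relieving Z isomer, and PPh3 reduces the hydroperoxide with retention.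

Step 6
Reactants: 11 2-methylbut-3-en-2-ol; 3 (E)-but-2-enal
Product: 13 (E)-4-methyl-4-(trimethylsilyloxy)pent-2-enal, via hydroxy enal 12 (not isolated)
Conditions: 3 (3 equiv), second-generation Hoveyda–Grubbs catalyst RuCl2(SIMes)(=CH-C6H4-2-OiPr) (2 mol%), CH2Cl2, 40 °C; then imidazole, Me3SiCl, 0 °C; distil
Reagents that add atoms: chlorotrimethylsilane C[Si](C)(C)Cl
Why: E-selective cross-metathesis of a tertiary allylic alcohol with an enal, followed by silylation so that the aldehyde carries no acidic proton into the enolate step.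

Step 7
Reactants: 10 (4aR,7S,8Z,11aR)-7-hydroxy lactone; 13 (E)-4-methyl-4-(trimethylsilyloxy)pent-2-enal
Product: 15 (4E,4aS,7S,8Z,11aR)-7-acetoxy-4-[(E)-4-methyl-4-(trimethylsilyloxy)pent-2-en-1-ylidene]-7-methyl-11-methylidene-Δ8-cyclonona[c]pyran-3-one δ-lactone, via bis-acetate aldol adduct 14 (not isolated)
Conditions: LDA (LiN(iPr)2, 2.2 equiv), THF, −78 °C; 13 (1.3 equiv); Ac2O (3 equiv), −78→0 °C; DBU (3 equiv), 23 °C
Reagents that add atoms: acetic anhydride CC(=O)OC(C)=O
Why: Aldol condensation: the lactone enolate (as alkoxide/enolate dianion) adds 1,2 to the enal, both alkoxides are acetylated, and E1cB loss of the β-acetate gives the (E)-alkylidene lactone (C13 anti to the carbonyl, syn to C4a); the tertiary C7 acetate is a bystander removed in step 8.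

Step 8
Reactants: 15 (4E,4aS,7S,8Z,11aR)-alkylidene lactone
Product: 16 (2E,4E)-2-[(1S,4S,5Z,9R)-4-hydroxy-9-(hydroxymethyl)-4-methyl-8-methylidenecyclonon-5-en-1-yl]-6-methyl-6-(trimethylsilyloxy)hepta-2,4-dien-1-ol
Conditions: DIBAL-H (iBu2AlH, 7 equiv), CH2Cl2, −78→0 °C; aq. KNaC4H4O6
Reagents that add atoms: none
Why: 1,2-Reduction of the conjugated lactone to the 1,5-diol with reductive cleavage of the C7 acetate; the silyl ether and all olefin geometries are retained.

Step 9
Reactants: 16 triene triol
Product: 17 (4R,4aS,7S,8Z,11aR)-tetrahydrofuran carbinol (C1–O–C4 ether, C3H2OH and (1E)-4-methylpenta-1,3-dienyl on C4; the destearoyl target)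
Conditions: PPTS (20 mol%), CH2Cl2, 0→23 °C
Reagents that add atoms: none
Why: Acid-induced SN2''-type (vinylogous SN1) cycloetherification: the doubly allylic tertiary C15–OSiMe3 ionises far more readily than the simple allylic C7–OH, the pentadienyl cation is captured 5-exo at its C4 terminus by C1–OH, and A(1,3) strain (H-4a eclipsing C4=C12 because C13 is syn to C4a) exposes the C11a-side face so that the dienyl group ends cis to H-4a (4R), with C12=C13 formed E from the s-trans triene.

Step 10
Reactants: 17 tetrahydrofuran carbinol; 18 octadecanoyl chloride (stearoyl chloride)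
Product: 19 CNP0274030.1
Conditions: pyridine, DMAP (5 mol%), CH2Cl2, 0 °C
Reagents that add atoms: none
Why: Nucleophilic-catalysed acylation (esterification) of the only primary alcohol; the tertiary allylic C7–OH does not react with 1.1 equiv of acid chloride at 0 °C.

**Compound list**

1 | (2E,6E)-farnesol | CC(C)=CCC/C(C)=C/CC/C(C)=C/CO | starting material
2 | (2E,6E)-farnesal | CC(C)=CCC/C(C)=C/CC/C(C)=C/C=O | intermediate
3 | (E)-but-2-enal (crotonaldehyde) | C/C=C/C=O | starting material
4 | (2E,6E,10E)-3,7-dimethyldodeca-2,6,10-trienedial | O=C/C=C/CC/C(C)=C/CC/C(C)=C/C=O | intermediate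
5 | 2-[(1R,4E,9R)-9-formyl-4-methyl-8-methylidenecyclonon-4-en-1-yl]acetaldehyde | C=C1CC/C=C(\C)CC[C@H](CC=O)[C@H]1C=O | intermediate
6 | 2-[(1R,4E,9R)-9-(hydroxymethyl)-4-methyl-8-methylidenecyclonon-4-en-1-yl]ethan-1-ol | C=C1CC/C=C(\C)CC[C@H](CCO)[C@H]1CO | intermediate
7 | (4aR,7E,11aR)-7-methyl-11-methylidene-cyclonona[c]pyran-3-ol lactol (C3 epimers) | C=C1CC/C=C(\C)CC[C@H]2[C@H]1COC(O)C2 | intermediate
8 | (4aR,7E,11aR)-7-methyl-11-methylidene-cyclonona[c]pyran-3-one δ-lactone | C=C1CC/C=C(\C)CC[C@H]2[C@H]1COC(=O)C2 | intermediate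
9 | (4aR,7S,8Z,11aR)-7-hydroperoxy-7-methyl-11-methylidene-Δ8-lactone | C=C1C/C=C\[C@@](C)(OO)CC[C@H]2[C@H]1COC(=O)C2 | intermediate
10 | (4aR,7S,8Z,11aR)-7-hydroxy-7-methyl-11-methylidene-Δ8-lactone | C=C1C/C=C\[C@@](C)(O)CC[C@H]2[C@H]1COC(=O)C2 | intermediate
11 | 2-methylbut-3-en-2-ol | C=CC(C)(C)O | starting material
12 | (E)-4-hydroxy-4-methylpent-2-enal | O=C/C=C/C(C)(C)O | intermediate
13 | (E)-4-methyl-4-(trimethylsilyloxy)pent-2-enal | O=C/C=C/C(C)(C)O[Si](C)(C)C | intermediate
14 | (4aS,7S,8Z,11aR)-7-acetoxy-4-[(E)-1-acetoxy-4-methyl-4-(trimethylsilyloxy)pent-2-en-1-yl]-Δ8-lactone (C4/C12 diastereomers) | C=C1C/C=C\[C@@](C)(OC(C)=O)CC[C@H]2[C@H]1COC(=O)C2C(OC(C)=O)/C=C/C(C)(C)O[Si](C)(C)C | intermediate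
15 | (4E,4aS,7S,8Z,11aR)-7-acetoxy-4-[(E)-4-methyl-4-(trimethylsilyloxy)pent-2-en-1-ylidene]-Δ8-lactone | C=C1C/C=C\[C@@](C)(OC(C)=O)CC[C@H]2[C@H]1COC(=O)/C2=C/C=C/C(C)(C)O[Si](C)(C)C | intermediate
16 | (2E,4E)-2-[(1S,4S,5Z,9R)-4-hydroxy-9-(hydroxymethyl)-4-methyl-8-methylidenecyclonon-5-en-1-yl]-6-methyl-6-(trimethylsilyloxy)hepta-2,4-dien-1-ol | C=C1C/C=C\[C@@](C)(O)CC[C@H](/C(CO)=C\C=C\C(C)(C)O[Si](C)(C)C)[C@H]1CO | intermediate
17 | (4R,4aS,7S,8Z,11aR)-tetrahydrofuran carbinol (destearoyl target) | C=C1C/C=C\[C@@](C)(O)CC[C@H]2[C@H]1CO[C@@]2(/C=C/C=C(C)C)CO | intermediate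
18 | octadecanoyl chloride (stearoyl chloride) | CCCCCCCCCCCCCCCCCC(=O)Cl | starting material
19 | CNP0274030.1, (4R,4aS,7S,8Z,11aR,12E)-stearate | C=C1C/C=C\[C@@](C)(O)CC[C@H]2[C@H]1CO[C@@]2(/C=C/C=C(C)C)COC(=O)CCCCCCCCCCCCCCCCC | target

**Step count and risks**

Total steps: 10. Longest linear sequence: 9 (steps 1–5 and 7–10, from 1).

Most likely to fail, step 3. Closing an E-cyclononene by conjugate addition from an open chain has no direct precedent. Oligomerisation, attack through the γ-carbon, conjugation of the product aldehyde, and the sense and level of induction at C4a/C11a are all open. If it fails, the same C4a–C11a bond and exocyclic methylene can be made by a transannular sigmatropic ring contraction, setting out from 2. Oxidation with NaClO2/NaH2PO4/2-methylbut-2-ene gives (2E,6E)-farnesoic acid F1. Cross-metathesis with (Z)-but-2-ene-1,4-diol (same Ru catalyst) gives (2E,6E,10E)-12-hydroxy-3,7-dimethyldodeca-2,6,10-trienoic acid F2. 2,4,6-Trichlorobenzoyl chloride/Et3N, then DMAP at high dilution, closes (3E,7E,11E)-4,8-dimethyl-1-oxacyclotrideca-3,7,11-trien-2-one F3. Soft enolisation to the boron dienolate with an enantiopure 2-bromo-4,5-diphenyl-1,3-bis(tolylsulfonyl)-1,3,2-diazaborolidine (whichever enantiomer gives the required sense) and iPr2NEt triggers an enantioselective ester-enolate Claisen rearrangement. This contracts the 13-membered lactone to the nine-membered (1R,5E,9R)-9-ethenyl-6-methyl-2-methylidenecyclonon-5-ene-1-carboxylic acid F4, whose carboxyl-bearing centre can still be equilibrated to trans. LiAlH4 gives [(1R,5E,9R)-9-ethenyl-6-methyl-2-methylidenecyclonon-5-en-1-yl]methanol F5. 9-BBN then NaOH/H2O2 hydroborates only the vinyl group and comes back to the route at 6.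

Second, step 5. Singlet oxygen may instead abstract a methyl hydrogen (8-hydroperoxide with a 7-methylidene group) or give the E-Δ8 isomer.

Third, step 9. The cation may be captured at C13 or C15, or by the C7 hydroxyl; C4 may equilibrate; and the C7 allylic alcohol may ionise. The fallback sets out from 10 and replaces ionisation by an electrophile-triggered etherification on a C15-deoxy side chain. The step 7 protocol with commercial (E)-4-methylpent-2-enal gives the (4E,4aS,7S,8Z,11aR)-7-acetoxy-4-[(E)-4-methylpent-2-en-1-ylidene] lactone F6. DIBAL-H gives (2E,4E)-2-[(1S,4S,5Z,9R)-4-hydroxy-9-(hydroxymethyl)-4-methyl-8-methylidenecyclonon-5-en-1-yl]-6-methylhepta-2,4-dien-1-ol F7. N-Iodosuccinimide/NaHCO3 at −40 °C effects a 1,4-iodoetherification (C1–OH onto C4 under the same A(1,3) control, iodine at C14) to the (4R,4aS,7S,8Z,11aR,12E)-14-iodo tetrahydrofuran carbinol F8. DBU then eliminates across C14–C15 to the conjugated diene and comes back to the route at 17.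

**Further compounds**

F1 | step 3 | (2E,6E)-farnesoic acid | CC(C)=CCC/C(C)=C/CC/C(C)=C/C(=O)O
F2 | step 3 | (2E,6E,10E)-12-hydroxy-3,7-dimethyldodeca-2,6,10-trienoic acid | OC/C=C/CC/C(C)=C/CC/C(C)=C/C(=O)O
F3 | step 3 | (3E,7E,11E)-4,8-dimethyl-1-oxacyclotrideca-3,7,11-trien-2-one | O=C1/C=C(\C)CC/C=C(\C)CC/C=C/CO1
F4 | step 3 | (1R,5E,9R)-9-ethenyl-6-methyl-2-methylidenecyclonon-5-ene-1-carboxylic acid | C=C1CC/C=C(\C)CC[C@H](C=C)[C@H]1C(=O)O
F5 | step 3 | [(1R,5E,9R)-9-ethenyl-6-methyl-2-methylidenecyclonon-5-en-1-yl]methanol | C=C1CC/C=C(\C)CC[C@H](C=C)[C@H]1CO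
F6 | step 9 | (4E,4aS,7S,8Z,11aR)-7-acetoxy-4-[(E)-4-methylpent-2-en-1-ylidene]-7-methyl-11-methylidene-Δ8-lactone | C=C1C/C=C\[C@@](C)(OC(C)=O)CC[C@H]2[C@H]1COC(=O)/C2=C/C=C/C(C)C
F7 | step 9 | (2E,4E)-2-[(1S,4S,5Z,9R)-4-hydroxy-9-(hydroxymethyl)-4-methyl-8-methylidenecyclonon-5-en-1-yl]-6-methylhepta-2,4-dien-1-ol | C=C1C/C=C\[C@@](C)(O)CC[C@H](/C(CO)=C\C=C\C(C)C)[C@H]1CO
F8 | step 9 | (4R,4aS,7S,8Z,11aR,12E)-14-iodo tetrahydrofuran carbinol (C14 epimers) | C=C1C/C=C\[C@@](C)(O)CC[C@H]2[C@H]1CO[C@@]2(/C=C/C(I)C(C)C)CO
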